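Assumption: eudesmane numbering is used for positions (ring C5–C10, lactone C8–O–C12(=O)–C11(=C13)–C7, C14 = CH2O‑methacryloyl, C1 = CH2OAc), and the SMILES is read as (4S,6S,7R,8R), i.e. trans‑fused lactone with 6‑OH cis to the C7–C11 bond.

## Retrosynthetic overview

1. Target ⇒ C6/C14 diol (methacryloylation of the primary allylic OH last); exocyclic methylene ⇒ saturated trans‑lactone (Mannich/elimination).
2. C6 carbinol and C14 alcohol ⇒ bicyclic formyl‑enone (C6=O, C14=O) by catalyst‑controlled reduction.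
3. Six‑membered ring (formed second) ⇒ C5–C10 aldol cyclodehydration of a 1,5‑diketone that already carries the trans 8,12‑lactone.
4. 1,5‑Diketone ⇒ acyl‑radical addition (C6–C7) of a citronellal‑derived aldehyde to a (5R)‑butenolide.
5. Butenolide (ring formed first) ⇒ proline aldol (C8–C9) plus lactonisation. The ring order copies the presumed biogenesis (8,12‑lactone, then C5–C10 closure as in germacranolide → eudesmanolide); the C1–C10 bond is never made, so no fragmentation is needed.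

## Route

Step 1
Reactants: 1 (S)-citronellal
Product: 2 (6S)-8,8-dimethoxy-2,6-dimethyloct-2-ene
Conditions: HC(OMe)3 (1.5 equiv), PPTS (2 mol%), MeOH, 0 → 23 °C
Reagents that add atoms: trimethyl orthoformate, COC(OC)OC
Why: Acid‑catalysed acetalisation with the orthoformate as water scavenger masks the aldehyde, PPTS being too weak to trigger the ene cyclisation to isopulegol, and the stereocentre is untouched.

Step 2
Reactants: 2 (6S)-8,8-dimethoxy-2,6-dimethyloct-2-ene
Product: 4 (4S)-6,6-dimethoxy-4-methylhexan-1-ol, via ozonide 3 (not isolated)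
Conditions: O3, CH2Cl2, −78 °C; then NaBH4, MeOH, −78 → 23 °C
Reagents that add atoms: ozone, [O-][O+]=O
Why: Reductive ozonolysis cleaves the only C=C and borohydride takes the ozonide straight to the primary alcohol while the acetal is inert.

Step 3
Reactants: 4 (4S)-6,6-dimethoxy-4-methylhexan-1-ol
Product: 6 (4S)-4-methyl-6-oxohexyl acetate, via acetoxy acetal 5 (not isolated)
Conditions: Ac2O, pyridine, DMAP (cat.), CH2Cl2, 23 °C; then 1 M HCl, THF, 23 °C
Reagents that add atoms: acetic anhydride, CC(=O)OC(C)=O; water, O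
Why: Acetylation followed by mild aqueous‑acid acetal hydrolysis unmasks the aldehyde, whose β‑stereocentre cannot enolise.

Step 4
Reactants: 7 5-hydroxyfuran-2(5H)-one; 8 1,1-dimethoxypropan-2-one
Product: 10 (5R)-5-(3,3-dimethoxy-2-oxopropyl)furan-2(5H)-one, via hydroxy acid 9 (not isolated)
Conditions: L‑proline (30 mol%), 8 (5 equiv), DMSO, 23 °C
Reagents that add atoms: none
Why: Proposed new method: L‑proline forms the enamine only on the methyl side of 8 (the acetal side is blocked) and this attacks the re face of the ring‑opened aldehyde tautomer of 7 through the hydrogen‑bonded Houk–List transition state to set C8 as (R), after which the (Z)‑γ‑hydroxy acid lactonises spontaneously; the closest known chemistry is the proline‑catalysed aldol addition of pyruvaldehyde dimethyl acetal to aldehydes and the C5 substitution of 5‑hydroxyfuranone by ketone enols.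

Step 5
Reactants: 6 (4S)-4-methyl-6-oxohexyl acetate; 10 (5R)-5-(3,3-dimethoxy-2-oxopropyl)furan-2(5H)-one
Product: 11 (4S)-6-[(2R,3S)-2-(3,3-dimethoxy-2-oxopropyl)-5-oxooxolan-3-yl]-4-methyl-6-oxohexyl acetate
Conditions: 6 (1.5 equiv), (nBu4N)4W10O32 (2 mol%), MeCN, 390 nm LEDs, 25 °C, N2
Reagents that add atoms: none
Why: Decatungstate‑photocatalysed hydroacylation, in which hydrogen abstraction from the formyl C–H gives a nucleophilic acyl radical that adds to C7 of the butenolide anti to the C8 side chain (trans lactone, new C7 stereocentre) before back hydrogen transfer to C11.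

Step 6
Reactants: 11 (4S)-6-[(2R,3S)-2-(3,3-dimethoxy-2-oxopropyl)-5-oxooxolan-3-yl]-4-methyl-6-oxohexyl acetate
Product: 14 (4S)-4-[(3aS,7aR)-6-formyl-2,4-dioxo-2,3,3a,4,7,7a-hexahydro-1-benzofuran-5-yl]pentyl acetate, via ketol 12 (not isolated), via enone acetal 13 (not isolated)
Conditions: CSA (0.2 equiv), 4 Å MS, PhMe, 40 °C; then TFA–H2O 9:1, CH2Cl2, 0 °C
Reagents that add atoms: water, O
Why: Acid‑catalysed intramolecular aldol condensation (Robinson‑type cyclodehydration), in which only the C5 enol of the C6 ketone can reach a carbonyl through a six‑membered ring and the C10 α‑keto acetal is the most electrophilic carbonyl and cannot enolise towards C14, so the C5=C10 enone forms under conditions mild enough to keep the trans ring fusion, and wet TFA then hydrolyses the acetal.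

Step 7
Reactants: 14 (4S)-4-[(3aS,7aR)-6-formyl-2,4-dioxo-2,3,3a,4,7,7a-hexahydro-1-benzofuran-5-yl]pentyl acetate
Product: 15 (4S)-4-[(3aR,4S,7aR)-4-hydroxy-6-(hydroxymethyl)-2-oxo-2,3,3a,4,7,7a-hexahydro-1-benzofuran-5-yl]pentyl acetate
Conditions: (R)-Me-CBS (20 mol%), BH3·SMe2 (2.5 equiv), THF, −30 °C; MeOH quench
Reagents that add atoms: none
Why: Corey–Bakshi–Shibata reduction, in which borane reduces the aldehyde at once and the (R)‑oxazaborolidine, reading the fully substituted alkenyl carbon C5 as the large group, delivers hydride to give the (S) carbinol at C6 (OH cis to C7–C11) under catalyst control.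

Step 8
Reactants: 15 (4S)-4-[(3aR,4S,7aR)-4-hydroxy-6-(hydroxymethyl)-2-oxo-2,3,3a,4,7,7a-hexahydro-1-benzofuran-5-yl]pentyl acetate
Product: 16 (4S)-4-[(3aS,4S,7aR)-4-(tert-butyldimethylsilyloxy)-6-(tert-butyldimethylsilyloxymethyl)-2-oxo-2,3,3a,4,7,7a-hexahydro-1-benzofuran-5-yl]pentyl acetate
Conditions: TBSOTf (2.4 equiv), 2,6-lutidine (4 equiv), CH2Cl2, −78 → 0 °C
Reagents that add atoms: tert-butyldimethylsilyl triflate, CC(C)(C)[Si](C)(C)OS(=O)(=O)C(F)(F)F
Why: Silyl triflate silylation caps both the primary and the hindered pseudo‑axial secondary hydroxyl, so that no O–H and no alkoxide that could translactonise remains for the enolate step.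

Step 9
Reactants: 16 (4S)-4-[(3aS,4S,7aR)-4-(tert-butyldimethylsilyloxy)-6-(tert-butyldimethylsilyloxymethyl)-2-oxo-2,3,3a,4,7,7a-hexahydro-1-benzofuran-5-yl]pentyl acetate
Product: 19 (4S)-4-[(3aS,4S,7aR)-4-(tert-butyldimethylsilyloxy)-6-(tert-butyldimethylsilyloxymethyl)-3-methylidene-2-oxo-2,3,3a,4,7,7a-hexahydro-1-benzofuran-5-yl]pentyl acetate, via Mannich base 17 (not isolated), via ammonium iodide 18 (not isolated)
Conditions: LiHMDS (1.15 equiv), THF, −78 °C; CH2=NMe2+ I− (2 equiv), −78 → 0 °C; then MeI, MeOH, 23 °C; then aq. NaHCO3, CH2Cl2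
Reagents that add atoms: Eschenmoser's salt, C=[N+](C)C.[I-]; iodomethane, CI (N‑methyl of 18 only)
Why: Eschenmoser α‑methylenation (Mannich reaction, N‑methylation, E1cB loss of trimethylamine), which works because the γ‑lactone α‑CH2 is several pK units more acidic than the acetate CH3, so one equivalent of base enolises only C11 and elimination can only give the exocyclic alkene.

Step 10
Reactants: 19 (4S)-4-[(3aS,4S,7aR)-4-(tert-butyldimethylsilyloxy)-6-(tert-butyldimethylsilyloxymethyl)-3-methylidene-2-oxo-2,3,3a,4,7,7a-hexahydro-1-benzofuran-5-yl]pentyl acetate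
Product: 20 (4S)-4-[(3aR,4S,7aR)-4-hydroxy-6-(hydroxymethyl)-3-methylidene-2-oxo-2,3,3a,4,7,7a-hexahydro-1-benzofuran-5-yl]pentyl acetate
Conditions: HF·pyridine, pyridine/THF, 0 → 23 °C
Reagents that add atoms: none
Why: Fluoride desilylation under buffered, non‑basic conditions removes both silyl ethers without translactonisation onto the C6 hydroxyl or conjugate addition to the methylene lactone.

Step 11
Reactants: 20 (4S)-4-[(3aR,4S,7aR)-4-hydroxy-6-(hydroxymethyl)-3-methylidene-2-oxo-2,3,3a,4,7,7a-hexahydro-1-benzofuran-5-yl]pentyl acetate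
Product: 21 [(3aR,4S,7aR)-5-[(2S)-5-acetoxypentan-2-yl]-4-hydroxy-3-methylidene-2-oxo-2,3,3a,4,7,7a-hexahydro-1-benzofuran-6-yl]methyl 2-methylprop-2-enoate (CNP0122587.1)
Conditions: methacrylic anhydride (1.1 equiv), Et3N, DMAP (5 mol%), CH2Cl2, −20 °C
Reagents that add atoms: methacrylic anhydride, C=C(C)C(=O)OC(=O)C(C)=C
Why: DMAP‑catalysed acylation at low temperature selects the unhindered primary allylic C14 hydroxyl over the pseudo‑axial C6 hydroxyl, which is flanked by the tetrasubstituted alkene and the ring fusion.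

## Compound list

1 | (S)-citronellal, (3S)-3,7-dimethyloct-6-enal | O=CC[C@@H](C)CCC=C(C)C | starting material
2 | (6S)-8,8-dimethoxy-2,6-dimethyloct-2-ene | COC(OC)C[C@@H](C)CCC=C(C)C | intermediate
3 | ozonide, 3-[(3S)-5,5-dimethoxy-3-methylpentyl]-5,5-dimethyl-1,2,4-trioxolane | COC(OC)C[C@@H](C)CCC1OOC(C)(C)O1 | intermediate
4 | (4S)-6,6-dimethoxy-4-methylhexan-1-ol | COC(OC)C[C@@H](C)CCCO | intermediate
5 | (4S)-6,6-dimethoxy-4-methylhexyl acetate | COC(OC)C[C@@H](C)CCCOC(C)=O | intermediate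
6 | (4S)-4-methyl-6-oxohexyl acetate | O=CC[C@@H](C)CCCOC(C)=O | intermediate
7 | 5-hydroxyfuran-2(5H)-one | OC1OC(=O)C=C1 | starting material
8 | 1,1-dimethoxypropan-2-one | COC(OC)C(C)=O | starting material
9 | (2Z,4R)-4-hydroxy-7,7-dimethoxy-6-oxohept-2-enoic acid | OC(=O)/C=C\[C@H](O)CC(=O)C(OC)OC | intermediate
10 | (5R)-5-(3,3-dimethoxy-2-oxopropyl)furan-2(5H)-one | COC(OC)C(=O)C[C@H]1OC(=O)C=C1 | intermediate
11 | (4S)-6-[(2R,3S)-2-(3,3-dimethoxy-2-oxopropyl)-5-oxooxolan-3-yl]-4-methyl-6-oxohexyl acetate | O=C(C[C@@H](C)CCCOC(C)=O)[C@H]1CC(=O)O[C@@H]1CC(=O)C(OC)OC | intermediate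
12 | ketol, (4S)-4-[(3aS,7aR)-6-(dimethoxymethyl)-6-hydroxy-2,4-dioxooctahydro-1-benzofuran-5-yl]pentyl acetate (ring C5 and C6 unassigned) | COC(OC)C1(O)C([C@@H](C)CCCOC(C)=O)C(=O)[C@H]2CC(=O)O[C@@H]2C1 | intermediate
13 | (4S)-4-[(3aS,7aR)-6-(dimethoxymethyl)-2,4-dioxo-2,3,3a,4,7,7a-hexahydro-1-benzofuran-5-yl]pentyl acetate | COC(OC)C1=C([C@@H](C)CCCOC(C)=O)C(=O)[C@H]2CC(=O)O[C@@H]2C1 | intermediate
14 | (4S)-4-[(3aS,7aR)-6-formyl-2,4-dioxo-2,3,3a,4,7,7a-hexahydro-1-benzofuran-5-yl]pentyl acetate | O=CC1=C([C@@H](C)CCCOC(C)=O)C(=O)[C@H]2CC(=O)O[C@@H]2C1 | intermediate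
15 | (4S)-4-[(3aR,4S,7aR)-4-hydroxy-6-(hydroxymethyl)-2-oxo-2,3,3a,4,7,7a-hexahydro-1-benzofuran-5-yl]pentyl acetate | OCC1=C([C@@H](C)CCCOC(C)=O)[C@@H](O)[C@H]2CC(=O)O[C@@H]2C1 | intermediate
16 | (4S)-4-[(3aS,4S,7aR)-4-(tert-butyldimethylsilyloxy)-6-(tert-butyldimethylsilyloxymethyl)-2-oxo-2,3,3a,4,7,7a-hexahydro-1-benzofuran-5-yl]pentyl acetate | CC(C)(C)[Si](C)(C)OCC1=C([C@@H](C)CCCOC(C)=O)[C@@H](O[Si](C)(C)C(C)(C)C)[C@H]2CC(=O)O[C@@H]2C1 | intermediate
17 | Mannich base, 3-(dimethylaminomethyl) derivative of 16 (C3 unassigned) | CC(C)(C)[Si](C)(C)OCC1=C([C@@H](C)CCCOC(C)=O)[C@@H](O[Si](C)(C)C(C)(C)C)[C@H]2C(CN(C)C)C(=O)O[C@@H]2C1 | intermediate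
18 | ammonium iodide, 3-(trimethylammoniomethyl) derivative of 16, iodide salt | CC(C)(C)[Si](C)(C)OCC1=C([C@@H](C)CCCOC(C)=O)[C@@H](O[Si](C)(C)C(C)(C)C)[C@H]2C(C[N+](C)(C)C)C(=O)O[C@@H]2C1.[I-] | intermediate
19 | (4S)-4-[(3aS,4S,7aR)-4-(tert-butyldimethylsilyloxy)-6-(tert-butyldimethylsilyloxymethyl)-3-methylidene-2-oxo-2,3,3a,4,7,7a-hexahydro-1-benzofuran-5-yl]pentyl acetate | CC(C)(C)[Si](C)(C)OCC1=C([C@@H](C)CCCOC(C)=O)[C@@H](O[Si](C)(C)C(C)(C)C)[C@H]2C(=C)C(=O)O[C@@H]2C1 | intermediate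
20 | (4S)-4-[(3aR,4S,7aR)-4-hydroxy-6-(hydroxymethyl)-3-methylidene-2-oxo-2,3,3a,4,7,7a-hexahydro-1-benzofuran-5-yl]pentyl acetate | OCC1=C([C@@H](C)CCCOC(C)=O)[C@@H](O)[C@H]2C(=C)C(=O)O[C@@H]2C1 | intermediate
21 | [(3aR,4S,7aR)-5-[(2S)-5-acetoxypentan-2-yl]-4-hydroxy-3-methylidene-2-oxo-2,3,3a,4,7,7a-hexahydro-1-benzofuran-6-yl]methyl 2-methylprop-2-enoate | C=C(C)C(=O)OCC1=C([C@@H](C)CCCOC(C)=O)[C@@H](O)[C@H]2C(=C)C(=O)O[C@@H]2C1 | target

## Step count and risks

Total steps: 11. Longest linear sequence: 10 (steps 1–3, then 5–11); step 4 is a one‑step branch.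

Steps most likely to fail:

Step 4 (aldol/lactonisation on the lactol). The amine may be sequestered by 7 as an N,O‑acetal, and the β‑acyloxy ketone product could eliminate under amine catalysis and so racemise. The fallback sets out from 8 and comes back at 10. L‑proline aldol of 8 with commercial ethyl (E)-4-oxobut-2-enoate, a normal open‑chain acceptor, gives ethyl (2E,4R)-4-hydroxy-7,7-dimethoxy-6-oxohept-2-enoate F1, which carries a poor leaving group and is configurationally robust. Sensitised irradiation (thioxanthone, 365 nm, MeCN) then isomerises the enoate to ethyl (2Z,4R)-4-hydroxy-7,7-dimethoxy-6-oxohept-2-enoate F2, which lactonises under catalytic CSA with loss of ethanol to 10.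

Step 5 (intermolecular acyl‑radical addition). The γ‑substituted butenolide is a sluggish acceptor, and decarbonylation or competing hydrogen abstraction from 10 may win. The fallback sets out from 6 and comes back at 11, coupling at the alcohol oxidation level. NaBH4 reduces 6 to (4S)-6-hydroxy-4-methylhexyl acetate F3. Hydrogen‑bond‑assisted photoredox HAT (Ir photocatalyst, quinuclidine, Bu4N H2PO4, blue LEDs) generates its α‑hydroxyalkyl radical, which adds to C7 of 10 anti to the side chain. This gives (4S)-6-[(2R,3R)-2-(3,3-dimethoxy-2-oxopropyl)-5-oxooxolan-3-yl]-6-hydroxy-4-methylhexyl acetate F4 as a carbinol mixture, and buffered Dess–Martin oxidation of the crude material returns 11.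

Step 7 (catalyst‑controlled C6 reduction). The substrate has a bulky α′ centre as well as the substituted alkene, so the CBS large/small assignment may be poor or mismatched. The fallback sets out from 14 and comes back at 15, using substrate control. NaBH(OAc)3 reduces only the aldehyde to (4S)-4-[(3aS,7aR)-6-(hydroxymethyl)-2,4-dioxo-2,3,3a,4,7,7a-hexahydro-1-benzofuran-5-yl]pentyl acetate F5. K‑Selectride at −78 °C then attacks the enone carbonyl along the equatorial trajectory (away from the axial H at C8) to give the pseudo‑axial (S) alcohol 15.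

Further compounds
F1 | step 4 | ethyl (2E,4R)-4-hydroxy-7,7-dimethoxy-6-oxohept-2-enoate | CCOC(=O)/C=C/[C@H](O)CC(=O)C(OC)OC
F2 | step 4 | ethyl (2Z,4R)-4-hydroxy-7,7-dimethoxy-6-oxohept-2-enoate | CCOC(=O)/C=C\[C@H](O)CC(=O)C(OC)OC
F3 | step 5 | (4S)-6-hydroxy-4-methylhexyl acetate | OCC[C@@H](C)CCCOC(C)=O
F4 | step 5 | (4S)-6-[(2R,3R)-2-(3,3-dimethoxy-2-oxopropyl)-5-oxooxolan-3-yl]-6-hydroxy-4-methylhexyl acetate | OC(C[C@@H](C)CCCOC(C)=O)[C@H]1CC(=O)O[C@@H]1CC(=O)C(OC)OC
F5 | step 7 | (4S)-4-[(3aS,7aR)-6-(hydroxymethyl)-2,4-dioxo-2,3,3a,4,7,7a-hexahydro-1-benzofuran-5-yl]pentyl acetate | OCC1=C([C@@H](C)CCCOC(C)=O)C(=O)[C@H]2CC(=O)O[C@@H]2C1
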